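**Plan**

- Retrosynthesis: the phenols are benzylated and the C4 methyl is traced back to CH2SO2Ph. Then C4–C5 is cut (radical ring closure), then O1–C5 (carbenoid O–H insertion), then the alkene carbon–sulfonyl carbon double bond (cross-metathesis), and last C2–C3 (crotylboration of O-benzylsyringaldehyde).
- Forward: C2–C3 is made first, the ether O1–C5 second and the vinyl sulfone third. The only ring, the oxolane, closes last through C4–C5; desulfonylation and debenzylation finish the synthesis.
- Enabling feature: in the oxolane (O1, C2, C3, C4, C5) the aryl groups on C2 and C5 and the methyl on C4 lie on one face and the methyl on C3 on the other. This is the pattern delivered by an all-pseudo-equatorial chair transition state of a 2-oxahex-5-enyl radical centred on C5.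
- Stereochemistry: C2 and C3 (anti, both S) come from a chiral phosphoric acid-catalysed crotylboration with the E boronate. C4 and C5 are set relative to them in the radical closure. The acid-bearing carbon is carried as an epimer mixture because decarboxylation erases it.

Key step: step 8

Remark: (S)-TRIP is assumed to direct the crotyl group to the Si face of aldehyde 2, mirroring the Re-face attack expected of the (R) acid on simple aryl aldehydes. Oxolane atoms are numbered O1, C2 (the former carbinol carbon), C3, C4, C5 throughout.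

**Route**

Step 1
Reactants: 1 syringaldehyde
Product: 2 4-(benzyloxy)-3,5-dimethoxybenzaldehyde
Conditions: BnBr, K2CO3, DMF, rt
Reagents that add atoms: benzyl bromide, BrCc1ccccc1
Why: Williamson etherification, in which the phenoxide formed with K2CO3 displaces bromide by SN2, masks the phenol from the carbenoid, the ruthenium carbene and the photocatalyst used later.

Step 2
Reactants: 2 4-(benzyloxy)-3,5-dimethoxybenzaldehyde; 3 (E)-crotylboronic acid pinacol ester
Product: 5 (1S,2S)-1-[4-(benzyloxy)-3,5-dimethoxyphenyl]-2-methylbut-3-en-1-ol, via pinacol borate ester 4 (not isolated)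
Conditions: (S)-TRIP (5 mol%), toluene, −30 °C; then aqueous NaHCO3 work-up
Reagents that add atoms: none
Why: In this chiral phosphoric acid-catalysed crotylboration the closed chair (Zimmerman–Traxler) transition state should turn the E geometry of 3 into the anti C1/C2 relationship, while the (S) acid, hydrogen-bonded to a boronate oxygen and the formyl hydrogen, should direct attack to the Si face, so that hydrolysis of borate 4 gives the 1S,2S alcohol.

Step 3
Reactants: 6 (4-hydroxy-3,5-dimethoxyphenyl)acetic acid
Product: 7 benzyl [4-(benzyloxy)-3,5-dimethoxyphenyl]acetate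
Conditions: BnBr (2.5 equiv), K2CO3, DMF, 60 °C
Reagents that add atoms: benzyl bromide, BrCc1ccccc1
Why: Double Williamson-type alkylation, in which carbonate generates both carboxylate and phenoxide and each displaces bromide, installs ester and ether in one operation without touching the weakly acidic benzylic CH2.

Step 4
Reactants: 7 benzyl [4-(benzyloxy)-3,5-dimethoxyphenyl]acetate
Product: 8 benzyl 2-[4-(benzyloxy)-3,5-dimethoxyphenyl]-2-diazoacetate
Conditions: p-ABSA, DBU, MeCN, 0 °C to rt
Reagents that add atoms: 4-acetamidobenzenesulfonyl azide (p-ABSA), CC(=O)Nc1ccc(cc1)S(=O)(=O)N=[N+]=[N-]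
Why: Regitz diazo transfer, in which the DBU-generated ester enolate takes N2 from the sulfonyl azide, is the standard entry to aryl diazoacetates.

Step 5
Reactants: 5 (1S,2S)-1-[4-(benzyloxy)-3,5-dimethoxyphenyl]-2-methylbut-3-en-1-ol; 8 benzyl 2-[4-(benzyloxy)-3,5-dimethoxyphenyl]-2-diazoacetate
Product: 9 benzyl 2-[4-(benzyloxy)-3,5-dimethoxyphenyl]-2-{[(1S,2S)-1-[4-(benzyloxy)-3,5-dimethoxyphenyl]-2-methylbut-3-en-1-yl]oxy}acetate (both epimers at the acetate carbon)
Conditions: Rh2(OAc)4 (1 mol%), CH2Cl2, rt, slow addition of 8 to 5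
Reagents that add atoms: none
Why: In this rhodium-carbenoid O–H insertion the donor/acceptor carbenoid should be trapped by the hydroxyl group through an oxonium ylide and proton shift faster than it cyclopropanates the unactivated terminal alkene; the new centre forms as both epimers, which is harmless because step 8 destroys it.

Step 6
Reactants: 9 benzyl ester from step 5 (both epimers)
Product: 10 2-[4-(benzyloxy)-3,5-dimethoxyphenyl]-2-{[(1S,2S)-1-[4-(benzyloxy)-3,5-dimethoxyphenyl]-2-methylbut-3-en-1-yl]oxy}acetic acid (both epimers)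
Conditions: LiOH·H2O, THF/H2O, rt; then 1 M HCl to pH 3 at 0 °C
Reagents that add atoms: lithium hydroxide, [Li+].[OH-]
Why: Saponification by acyl–oxygen cleavage leaves all ethers intact, and running it before the vinyl sulfone is installed keeps hydroxide away from that Michael acceptor.

Step 7
Reactants: 10 alkenyl acid from step 6 (both epimers); 11 phenyl vinyl sulfone
Product: 12 2-[4-(benzyloxy)-3,5-dimethoxyphenyl]-2-{[(1S,2S,3E)-1-[4-(benzyloxy)-3,5-dimethoxyphenyl]-2-methyl-4-(phenylsulfonyl)but-3-en-1-yl]oxy}acetic acid (both epimers)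
Conditions: second-generation Hoveyda–Grubbs catalyst RuCl2(H2IMes)(=CH-C6H4-2-OiPr) (5 mol%), 11 (3 equiv), CH2Cl2, 40 °C
Reagents that add atoms: none
Why: Olefin cross-metathesis of a terminal alkene with a vinyl sulfone that does not homodimerise is known to give E-alkenyl sulfones with phosphine-free ruthenium carbenes; the free acid is tolerated and the two stereocentres are not involved.

Step 8
Reactants: 12 vinyl sulfone acid from step 7 (both epimers)
Product: 13 (2S,3S,4S,5R)-2,5-bis[4-(benzyloxy)-3,5-dimethoxyphenyl]-3-methyl-4-[(phenylsulfonyl)methyl]oxolane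
Conditions: [Ir(dF(CF3)ppy)2(dtbbpy)]PF6 (2 mol%), K2HPO4, degassed DMF (0.02 M), blue LEDs, rt
Reagents that add atoms: none
Why: Single-electron oxidation of the carboxylate of 12 by the photoexcited trivalent iridium complex and loss of CO2 give the same planar C5 benzylic α-oxy radical from either epimer; it adds to the alkene carbon that becomes C4, and the α-sulfonyl radical is reduced by the divalent iridium species and protonated, closing the catalytic cycle. The closest known reaction type is the photoredox decarboxylative Giese addition of α-alkoxy acids to vinyl sulfones, here run intramolecularly. The oxolane closes in 5-exo-trig mode, favoured over 6-endo kinetically and by the polarisation of the vinyl sulfone, whose β-carbon lies five atoms from the radical centre. C4 is set by the chair-like Beckwith–Houk transition state with the C2 aryl and C3 methyl pseudo-equatorial, which should place the sulfonylmethyl arm trans to the C3 methyl and cis to the C2 aryl. C5 is set in the same transition state by the aryl on the radical carbon also lying pseudo-equatorial, hence cis to the C2 aryl and to the C4 arm. The step needs diastereocontrol relative to C2 and C3 and convergence of both epimers: the anti pair from step 2 supplies the first and the planarity of the radical the second, with the cis preference at C5 expected to be the least pronounced element.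

Step 9
Reactants: 13 sulfonylmethyl oxolane from step 8
Product: 14 (2S,3S,4S,5R)-2,5-bis[4-(benzyloxy)-3,5-dimethoxyphenyl]-3,4-dimethyloxolane
Conditions: 6% Na(Hg), Na2HPO4, MeOH/THF, −20 °C to rt
Reagents that add atoms: none
Why: Reductive desulfonylation, in which electron transfer from sodium amalgam cleaves the alkyl C–S bond and the buffered methanol protonates the carbanion, should turn CH2SO2Ph into the C4 methyl without touching the ring stereocentres, the benzyl ethers or the oxolane C–O bonds.

Step 10
Reactants: 14 bis-benzyl ether from step 9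
Product: 15 4,4'-[(2S,3S,4S,5R)-3,4-dimethyloxolane-2,5-diyl]bis(2,6-dimethoxyphenol)
Conditions: H2 (1 atm), 10% Pd/C, EtOAc, rt
Reagents that add atoms: none
Why: Catalytic hydrogenolysis over zerovalent palladium on carbon cleaves aryl O-benzyl bonds much faster than the dialkyl benzylic C–O bonds of the oxolane in a neutral solvent, so both phenols should be freed with the ring and its four stereocentres intact if hydrogen uptake is stopped promptly.

**Compound list**

1 | syringaldehyde | COc1cc(C=O)cc(OC)c1O | starting material
2 | 4-(benzyloxy)-3,5-dimethoxybenzaldehyde | COc1cc(C=O)cc(OC)c1OCc1ccccc1 | intermediate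
3 | (E)-crotylboronic acid pinacol ester | C/C=C/CB1OC(C)(C)C(C)(C)O1 | starting material
4 | 2-{[(1S,2S)-1-[4-(benzyloxy)-3,5-dimethoxyphenyl]-2-methylbut-3-en-1-yl]oxy}-4,4,5,5-tetramethyl-1,3,2-dioxaborolane | CC1(C)OB(O[C@H](c2cc(OC)c(OCc3ccccc3)c(OC)c2)[C@@H](C)C=C)OC1(C)C | intermediate
5 | (1S,2S)-1-[4-(benzyloxy)-3,5-dimethoxyphenyl]-2-methylbut-3-en-1-ol | O[C@H](c1cc(OC)c(OCc2ccccc2)c(OC)c1)[C@@H](C)C=C | intermediate
6 | (4-hydroxy-3,5-dimethoxyphenyl)acetic acid | COc1cc(CC(=O)O)cc(OC)c1O | starting material
7 | benzyl [4-(benzyloxy)-3,5-dimethoxyphenyl]acetate | COc1cc(CC(=O)OCc2ccccc2)cc(OC)c1OCc1ccccc1 | intermediate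
8 | benzyl 2-[4-(benzyloxy)-3,5-dimethoxyphenyl]-2-diazoacetate | COc1cc(C(=[N+]=[N-])C(=O)OCc2ccccc2)cc(OC)c1OCc1ccccc1 | intermediate
9 | benzyl 2-[4-(benzyloxy)-3,5-dimethoxyphenyl]-2-{[(1S,2S)-1-[4-(benzyloxy)-3,5-dimethoxyphenyl]-2-methylbut-3-en-1-yl]oxy}acetate, both epimers at the acetate carbon | O=C(OCc1ccccc1)C(O[C@H](c1cc(OC)c(OCc2ccccc2)c(OC)c1)[C@@H](C)C=C)c1cc(OC)c(OCc2ccccc2)c(OC)c1 | intermediate
10 | 2-[4-(benzyloxy)-3,5-dimethoxyphenyl]-2-{[(1S,2S)-1-[4-(benzyloxy)-3,5-dimethoxyphenyl]-2-methylbut-3-en-1-yl]oxy}acetic acid, both epimers | OC(=O)C(O[C@H](c1cc(OC)c(OCc2ccccc2)c(OC)c1)[C@@H](C)C=C)c1cc(OC)c(OCc2ccccc2)c(OC)c1 | intermediate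
11 | phenyl vinyl sulfone | C=CS(=O)(=O)c1ccccc1 | starting material
12 | 2-[4-(benzyloxy)-3,5-dimethoxyphenyl]-2-{[(1S,2S,3E)-1-[4-(benzyloxy)-3,5-dimethoxyphenyl]-2-methyl-4-(phenylsulfonyl)but-3-en-1-yl]oxy}acetic acid, both epimers | OC(=O)C(O[C@H](c1cc(OC)c(OCc2ccccc2)c(OC)c1)[C@@H](C)/C=C/S(=O)(=O)c1ccccc1)c1cc(OC)c(OCc2ccccc2)c(OC)c1 | intermediate
13 | (2S,3S,4S,5R)-2,5-bis[4-(benzyloxy)-3,5-dimethoxyphenyl]-3-methyl-4-[(phenylsulfonyl)methyl]oxolane | COc1cc([C@H]2O[C@@H](c3cc(OC)c(OCc4ccccc4)c(OC)c3)[C@@H](CS(=O)(=O)c3ccccc3)[C@@H]2C)cc(OC)c1OCc1ccccc1 | intermediate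
14 | (2S,3S,4S,5R)-2,5-bis[4-(benzyloxy)-3,5-dimethoxyphenyl]-3,4-dimethyloxolane | COc1cc([C@H]2O[C@@H](c3cc(OC)c(OCc4ccccc4)c(OC)c3)[C@@H](C)[C@@H]2C)cc(OC)c1OCc1ccccc1 | intermediate
15 | 4,4'-[(2S,3S,4S,5R)-3,4-dimethyloxolane-2,5-diyl]bis(2,6-dimethoxyphenol) | COc1cc([C@H]2O[C@@H](c3cc(OC)c(O)c(OC)c3)[C@@H](C)[C@@H]2C)cc(OC)c1O | target

**Summary**

Total step count: 10. Longest linear sequence: 8 steps (steps 1, 2, 5, 6, 7, 8, 9, 10; the branch through steps 3 and 4 is equally long).

Steps most likely to fail:

1. Step 8. The excited photocatalyst may oxidise the trialkoxyaryl rings or the electron-rich α-oxy benzylic radical faster than the ring closes, diverting material to oxocarbenium-derived products, and the facial preference at C5 may be modest. The fallback generates the same radical reductively, with no strong oxidant present. It sets out from 12, which is coupled with N-hydroxyphthalimide (DIC, cat. DMAP, CH2Cl2) to the 1,3-dioxoisoindolin-2-yl ester of 12, F1. Irradiation of this ester with Ru(bpy)3(PF6)2, Hantzsch ester and iPr2NEt in CH2Cl2 under blue LEDs should fragment it by electron transfer from the reduced ruthenium photocatalyst, lose CO2, cyclise through the same chair transition state and end by hydrogen-atom transfer from the dihydropyridine. The fallback rejoins the route at 13.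

2. Step 7. Metathesis may stall because the alkene is α-branched and flanked by a bulky aryl ether, while the electron-poor partner reacts slowly and the catalyst decays. The fallback builds the vinyl sulfone by olefination instead. It sets out from 10, which is cleaved by Lemieux–Johnson oxidation (cat. OsO4, NaIO4, 2,6-lutidine, dioxane/H2O) to 2-[4-(benzyloxy)-3,5-dimethoxyphenyl]-2-{[(1S,2R)-1-[4-(benzyloxy)-3,5-dimethoxyphenyl]-2-methyl-3-oxopropyl]oxy}acetic acid F2. Horner–Wadsworth–Emmons reaction of this aldehyde with diethyl [(phenylsulfonyl)methyl]phosphonate under Masamune–Roush conditions (LiCl, excess iPr2NEt, MeCN) should give the E-vinyl sulfone with little epimerisation of the α-methyl centre. The fallback rejoins the route at 12.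

3. Step 5. The carbenoid may lose chemoselectivity, cyclopropanating the terminal alkene or dimerising in preference to insertion into the hindered secondary hydroxyl group. The fallback forms the ether by substitution instead of carbene transfer. It sets out from 7, whose lithium enolate (LiN(SiMe3)2, THF, −78 °C) is brominated with NBS to benzyl 2-[4-(benzyloxy)-3,5-dimethoxyphenyl]-2-bromoacetate F3. The sodium alkoxide of 5 (NaH, THF, 0 °C) then displaces the activated benzylic bromide in a Williamson etherification. The fallback rejoins the route at 9, again as an epimer mixture.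

**Further compounds**

F1 | step 8 | 1,3-dioxoisoindolin-2-yl 2-[4-(benzyloxy)-3,5-dimethoxyphenyl]-2-{[(1S,2S,3E)-1-[4-(benzyloxy)-3,5-dimethoxyphenyl]-2-methyl-4-(phenylsulfonyl)but-3-en-1-yl]oxy}acetate, both epimers | O=C(ON1C(=O)c2ccccc2C1=O)C(O[C@H](c1cc(OC)c(OCc2ccccc2)c(OC)c1)[C@@H](C)/C=C/S(=O)(=O)c1ccccc1)c1cc(OC)c(OCc2ccccc2)c(OC)c1
F2 | step 7 | 2-[4-(benzyloxy)-3,5-dimethoxyphenyl]-2-{[(1S,2R)-1-[4-(benzyloxy)-3,5-dimethoxyphenyl]-2-methyl-3-oxopropyl]oxy}acetic acid, both epimers | OC(=O)C(O[C@H](c1cc(OC)c(OCc2ccccc2)c(OC)c1)[C@@H](C)C=O)c1cc(OC)c(OCc2ccccc2)c(OC)c1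
F3 | step 5 | benzyl 2-[4-(benzyloxy)-3,5-dimethoxyphenyl]-2-bromoacetate, racemic | COc1cc(C(Br)C(=O)OCc2ccccc2)cc(OC)c1OCc1ccccc1
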